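The cyclohexane (C6 methine, C7 carbinol, C8 and C9 methylenes, C10 bromomethine, C11 quaternary carbon) is closed at C7–C8, after which only functional-group work remains. The route exploits the 1,4-relationship between the C7 carbinol and C10: with C10 as a ketone, C8 is its homoenolate carbon. C10, C9 and C8 are therefore carried as a cyclopropanol, and its strain-releasing opening delivers C8 to the C7 methyl ketone, forming the ring and the C7 stereocentre in one operation. The precursor is an acyclic keto cyclopropanol whose C6/C11 stereodiad is set on a butyrolactone template; bromide (by inversion) and the vinyl carbinol (Sharpless epoxidation) follow.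

Key step: step 9

Remark: atom labels follow the open-chain isoprenoid numbering (C1=C2 vinyl, C3 side-chain carbinol, C4 and C5 chain, C6–C11 ring, C12–C15 4-methylpent-3-enyl chain); compounds 1, 6 and 12 are assumed to be catalogue compounds.

Step 1
Reactants: 1 (R)-γ-valerolactone
Product: 3 (5R)-5-methylfuran-2(5H)-one, via α-phenylselanyl lactone 2 (not isolated)
Conditions: LiN(iPr)2, THF, −78 °C; PhSeBr; then 30% H2O2, CH2Cl2, 0 °C → rt
Reagents that add atoms: none
Why: α-Selenenylation of the lactone enolate followed by selenoxide syn-elimination should install the C6=C11 double bond without touching the C7 stereocentre.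

Step 2
Reactants: 3 (5R)-5-methylfuran-2(5H)-one
Product: 5 (3S,4S,5R)-4-ethenyl-3,5-dimethyloxolan-2-one, via bromomagnesium enolate 4 (not isolated)
Conditions: CH2=CHMgBr (2.2 equiv), CuI (1.1 equiv), THF, −78 → −40 °C; then CH3I, DMPU, −40 → 0 °C
Reagents that add atoms: vinylmagnesium bromide (C=C[Mg]Br); iodomethane (CI)
Why: In this tandem cuprate conjugate addition/enolate alkylation the vinyl group should add to C6 anti to the C7 methyl (setting 6S) and iodomethane should enter at C11 anti to the new vinyl group, a configuration that step 6 overwrites.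

Step 3
Reactants: 6 but-2-yn-1-ol
Product: 7 (but-2-yn-1-yloxy)(tert-butyl)dimethylsilane
Conditions: TBSCl, imidazole, DMF, rt
Reagents that add atoms: tert-butyldimethylsilyl chloride (CC(C)(C)[Si](C)(C)Cl)
Why: Routine silylation of a primary alcohol gives the silyl ether.

Step 4
Reactants: 7 (but-2-yn-1-yloxy)(tert-butyl)dimethylsilane
Product: 9 (E)-tert-butyl[(3-iodobut-2-en-1-yl)oxy]dimethylsilane, via alkenylzirconocene 8 (not isolated)
Conditions: Cp2Zr(H)Cl (1.8 equiv), THF, 50 °C; then N-iodosuccinimide, 0 °C
Reagents that add atoms: N-iodosuccinimide (O=C1CCC(=O)N1I)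
Why: syn-Hydrozirconation under equilibrating conditions should place zirconium on the methyl-bearing alkyne carbon, and iododezirconation with retention should give the (E)-iodide.

Step 5
Reactants: 5 (3S,4S,5R)-4-ethenyl-3,5-dimethyloxolan-2-one; 9 (E)-vinyl iodide
Product: 11 side-chain lactone (3S,4S,5R), via B-alkyl-9-BBN adduct 10 (not isolated)
Conditions: 9-BBN, THF, 0 °C → rt; then 9, Pd(dppf)Cl2 (5 mol%), AsPh3, Cs2CO3, DMF/H2O, rt
Reagents that add atoms: none
Why: Anti-Markovnikov hydroboration of the only alkene of 5 and B-alkyl Suzuki–Miyaura coupling with retention of the iodide geometry should join C4 to C3 and give the (E)-trisubstituted allylic silyl ether.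

Step 6
Reactants: 11 side-chain lactone; 12 5-iodo-2-methylpent-2-ene
Product: 14 quaternary lactone (3S,4S,5R), via lithium enolate 13 (not isolated)
Conditions: LiN(iPr)2, THF, −78 °C; then 12, DMPU, −78 → −20 °C
Reagents that add atoms: none
Why: In this diastereoselective lactone enolate alkylation the electrophile should enter anti to the adjacent C6 chain, placing the 4-methylpent-3-enyl group trans and the methyl cis to it and so fixing the quaternary C11 as S.

Step 7
Reactants: 14 quaternary lactone
Product: 15 cyclopropanol diol (6S; 7R; 11S)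
Conditions: EtMgBr (4 equiv, slow addition), Ti(OiPr)4 (30 mol%), THF, 0 °C → rt; aq. NH4Cl
Reagents that add atoms: ethylmagnesium bromide (CC[Mg]Br)
Why: Kulinkovich cyclopropanation of the lactone carbonyl C10 should give the 1-substituted cyclopropanol (new CH2 groups C8 and C9) and release the C7 alcohol, the trisubstituted alkenes and the silyl ether being inert to the titanacyclopropane.

Step 8
Reactants: 15 cyclopropanol diol
Product: 16 keto cyclopropanol (6S; 11S)
Conditions: (COCl)2, DMSO, CH2Cl2, −78 °C; Et3N, −78 → −20 °C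
Reagents that add atoms: none
Why: Swern oxidation should convert the secondary C7 carbinol into the methyl ketone, while the tertiary cyclopropanol has no carbinol hydrogen and the cold amine should not epimerise C6.

Step 9
Reactants: 16 keto cyclopropanol
Product: 18 hydroxy ketone (2S,3S,4R)-cyclohexanone, via zinc homoenolate 17 (not isolated)
Conditions: Et2Zn (1.1 equiv), THF, 0 °C → rt; then MgBr2·OEt2 (1.5 equiv), rt → 45 °C; pH 7 buffer
Reagents that add atoms: none
Why: Proposed new method: Et2Zn should convert the cyclopropanol (or its ring-closed hemiketal tautomer) into the ethylzinc cyclopropoxide, whose strained C10–CH2 bond opens to the chelated β-zincio ketone 17, and the C8–Zn bond should then add to the C7 carbonyl once MgBr2 activates it; the closest known reaction types are the Et2Zn-induced ring opening of cyclopropanols to zinc homoenolates, the magnesium-halide-accelerated addition of alkylzinc reagents to ketones and the titanium homoenolate aldol (homoaldol) addition. The cyclohexane closes in the 6-exo-trig mode, C8 attacking a carbonyl whose oxygen stays outside the new ring. The only new stereocentre, C7, should be set in a chair transition state with the C6 chain and the 4-methylpent-3-enyl group equatorial and the C11 methyl axial, in which the acetyl methyl takes the equatorial site to avoid a 1,3-diaxial clash with that methyl, so that the oxygen ends axial and cis to the C6 chain (7R). The step needs C8 to attack C7 rather than to be protonated, to transfer the ethyl group or to enolise toward C9; the aprotic non-basic medium, the intramolecular six-membered geometry and the release of cyclopropane strain should secure this, and opening of either cyclopropane C–CH2 bond gives the same homoenolate. No strong Lewis acid or base is present, so the trisubstituted alkenes, the allylic silyl ether and the epimerisable C6 centre should survive.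

Step 10
Reactants: 18 hydroxy ketone
Product: 19 (1R,2S,3S,4R)-cyclohexane-1,4-diol
Conditions: LiBH(s-Bu)3 (2.5 equiv), THF, −78 °C; then H2O
Reagents that add atoms: none
Why: In this substrate-controlled ketone reduction the bulky hydride should attack the C10 carbonyl from the equatorial direction, giving the axial (10R) alcohol trans to the axial C11 methyl.

Step 11
Reactants: 19 cyclohexane-1,4-diol
Product: 20 (1R,2S,3S,4S)-bromide silyl ether
Conditions: PPh3, CBr4, CH2Cl2, 0 °C → rt
Reagents that add atoms: carbon tetrabromide (BrC(Br)(Br)Br)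
Why: Appel bromination should displace the axial alkoxyphosphonium group by bromide with inversion to give the equatorial (10S) bromide, while the hindered tertiary C7 alcohol and the silyl ether should not react.

Step 12
Reactants: 20 bromide silyl ether
Product: 21 bromo allylic alcohol
Conditions: Bu4NF, THF, 0 °C
Reagents that add atoms: none
Why: Fluoride-mediated desilylation should free the allylic alcohol, and the equatorial neopentyl bromide has no antiperiplanar hydrogen and should resist elimination.

Step 13
Reactants: 21 bromo allylic alcohol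
Product: 22 (2S,3S)-epoxy alcohol
Conditions: Ti(OiPr)4 (10 mol%), L-(+)-diethyl tartrate (12 mol%), t-BuOOH, 4 Å molecular sieves, CH2Cl2, −20 °C
Reagents that add atoms: tert-butyl hydroperoxide (CC(C)(C)OO)
Why: Sharpless asymmetric epoxidation should oxidise only the allylic alcohol, and the L-(+)-tartrate ligand should deliver oxygen to the face that gives the (2S,3S)-epoxide, as it does for E-trisubstituted allylic alcohols of this type.

Step 14
Reactants: 22 epoxy alcohol
Product: 24 target, via epoxy iodide 23 (not isolated)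
Conditions: PPh3, I2, imidazole, CH2Cl2, 0 °C; filtration through silica; then Zn dust, AcOH, EtOH, 50 °C
Reagents that add atoms: none
Why: Appel-type iodination of the primary alcohol and zinc-induced reductive opening of the iodo epoxide (β-elimination) should unveil the C1=C2 vinyl group and the tertiary alcohol with the epoxide configuration at C3 retained (3S).

Compound list
1 | (R)-γ-valerolactone, (5R)-5-methyloxolan-2-one | C[C@H]1OC(=O)CC1 | starting material
2 | (5R)-5-methyl-3-(phenylselanyl)oxolan-2-one (C3 epimers) | C[C@H]1OC(=O)C([Se]c2ccccc2)C1 | intermediate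
3 | (5R)-5-methylfuran-2(5H)-one | C[C@H]1OC(=O)C=C1 | intermediate
4 | bromomagnesium enolate of (4S,5R)-4-ethenyl-5-methyloxolan-2-one | C[C@H]1OC(O[Mg]Br)=C[C@@H]1C=C | intermediate
5 | (3S,4S,5R)-4-ethenyl-3,5-dimethyloxolan-2-one | C[C@H]1OC(=O)[C@@H](C)[C@@H]1C=C | intermediate
6 | but-2-yn-1-ol | CC#CCO | starting material
7 | (but-2-yn-1-yloxy)(tert-butyl)dimethylsilane | CC#CCO[Si](C)(C)C(C)(C)C | intermediate
8 | [(2E)-4-(tert-butyldimethylsilyloxy)but-2-en-2-yl]chlorozirconocene | C/C(=C\CO[Si](C)(C)C(C)(C)C)[Zr](Cl)(C1C=CC=C1)C1C=CC=C1 | intermediate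
9 | (E)-tert-butyl[(3-iodobut-2-en-1-yl)oxy]dimethylsilane | C/C(I)=C\CO[Si](C)(C)C(C)(C)C | intermediate
10 | 9-{2-[(2R,3S,4S)-2,4-dimethyl-5-oxooxolan-3-yl]ethyl}-9-borabicyclo[3.3.1]nonane | C[C@H]1OC(=O)[C@@H](C)[C@@H]1CCB1C2CCCC1CCC2 | intermediate
11 | (3S,4S,5R)-4-[(3E)-5-(tert-butyldimethylsilyloxy)-3-methylpent-3-en-1-yl]-3,5-dimethyloxolan-2-one | C[C@H]1OC(=O)[C@@H](C)[C@@H]1CC/C(C)=C/CO[Si](C)(C)C(C)(C)C | intermediate
12 | 5-iodo-2-methylpent-2-ene | CC(C)=CCCI | starting material
13 | lithium enolate of lactone 11 | C[C@H]1OC(O[Li])=C(C)[C@@H]1CC/C(C)=C/CO[Si](C)(C)C(C)(C)C | intermediate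
14 | (3S,4S,5R)-4-[(3E)-5-(tert-butyldimethylsilyloxy)-3-methylpent-3-en-1-yl]-3,5-dimethyl-3-(4-methylpent-3-en-1-yl)oxolan-2-one | C[C@H]1OC(=O)[C@@](C)(CCC=C(C)C)[C@@H]1CC/C(C)=C/CO[Si](C)(C)C(C)(C)C | intermediate
15 | (2R,3S,6E)-8-(tert-butyldimethylsilyloxy)-3-[(2S)-2-(1-hydroxycyclopropyl)-6-methylhept-5-en-2-yl]-6-methyloct-6-en-2-ol | C[C@@H](O)[C@@H](CC/C(C)=C/CO[Si](C)(C)C(C)(C)C)[C@](C)(CCC=C(C)C)C1(O)CC1 | intermediate
16 | (3S,6E)-8-(tert-butyldimethylsilyloxy)-3-[(2S)-2-(1-hydroxycyclopropyl)-6-methylhept-5-en-2-yl]-6-methyloct-6-en-2-one | CC(=O)[C@@H](CC/C(C)=C/CO[Si](C)(C)C(C)(C)C)[C@](C)(CCC=C(C)C)C1(O)CC1 | intermediate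
17 | ethylzinc homoenolate (β-zincio ketone) formed by ring opening of 16; C8 bears zinc, C10 is a ketone | CC(=O)[C@@H](CC/C(C)=C/CO[Si](C)(C)C(C)(C)C)[C@](C)(CCC=C(C)C)C(=O)CC[Zn]CC | intermediate
18 | (2S,3S,4R)-3-[(3E)-5-(tert-butyldimethylsilyloxy)-3-methylpent-3-en-1-yl]-4-hydroxy-2,4-dimethyl-2-(4-methylpent-3-en-1-yl)cyclohexan-1-one | CC(C)(C)[Si](C)(C)OC/C=C(\C)CC[C@H]1[C@](C)(CCC=C(C)C)C(=O)CC[C@@]1(C)O | intermediate
19 | (1R,2S,3S,4R)-2-[(3E)-5-(tert-butyldimethylsilyloxy)-3-methylpent-3-en-1-yl]-1,3-dimethyl-3-(4-methylpent-3-en-1-yl)cyclohexane-1,4-diol | CC(C)(C)[Si](C)(C)OC/C=C(\C)CC[C@H]1[C@](C)(CCC=C(C)C)[C@H](O)CC[C@@]1(C)O | intermediate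
20 | (1R,2S,3S,4S)-4-bromo-2-[(3E)-5-(tert-butyldimethylsilyloxy)-3-methylpent-3-en-1-yl]-1,3-dimethyl-3-(4-methylpent-3-en-1-yl)cyclohexan-1-ol | CC(C)(C)[Si](C)(C)OC/C=C(\C)CC[C@H]1[C@](C)(CCC=C(C)C)[C@@H](Br)CC[C@@]1(C)O | intermediate
21 | (1R,2S,3S,4S)-4-bromo-2-[(3E)-5-hydroxy-3-methylpent-3-en-1-yl]-1,3-dimethyl-3-(4-methylpent-3-en-1-yl)cyclohexan-1-ol | OC/C=C(\C)CC[C@H]1[C@](C)(CCC=C(C)C)[C@@H](Br)CC[C@@]1(C)O | intermediate
22 | (1R,2S,3S,4S)-4-bromo-2-{2-[(2S,3S)-3-(hydroxymethyl)-2-methyloxiran-2-yl]ethyl}-1,3-dimethyl-3-(4-methylpent-3-en-1-yl)cyclohexan-1-ol | OC[C@@H]1O[C@@]1(C)CC[C@H]2[C@](C)(CCC=C(C)C)[C@@H](Br)CC[C@@]2(C)O | intermediate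
23 | (1R,2S,3S,4S)-4-bromo-2-{2-[(2S,3R)-3-(iodomethyl)-2-methyloxiran-2-yl]ethyl}-1,3-dimethyl-3-(4-methylpent-3-en-1-yl)cyclohexan-1-ol | IC[C@@H]1O[C@@]1(C)CC[C@H]2[C@](C)(CCC=C(C)C)[C@@H](Br)CC[C@@]2(C)O | intermediate
24 | (1R,2S,3S,4S)-4-bromo-2-[(3S)-3-hydroxy-3-methylpent-4-en-1-yl]-1,3-dimethyl-3-(4-methylpent-3-en-1-yl)cyclohexan-1-ol (CNP0237376.1) | C=C[C@@](C)(O)CC[C@H]1[C@](C)(CCC=C(C)C)[C@@H](Br)CC[C@@]1(C)O | target

Total step count: 14. Longest linear sequence: 12 steps (steps 1, 2 and 5–14 from lactone 1; the branch from alkyne 6 through steps 3–14 is equally long).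

Steps most likely to fail

1. Step 9 (proposed new method). The C8–Zn bond may fail to add to the ketone, because alkylzinc species are weak carbonyl nucleophiles. Ethyl transfer from zinc may compete. The homoenolate may be protonated to the ethyl ketone, or may enolise and close a five-membered ring through C9. Fallback with known chemistry: setting out from keto cyclopropanol 16, palladium-catalysed aerobic ring opening (Pd(OAc)2 10 mol%, pyridine, O2, toluene, 80 °C) should give the vinyl ketone F1. SmI2 (2.2 equiv, HMPA, THF, −78 °C, t-BuOH added only at the quench) should then join the C7 ketyl carbon to the enone terminus C8 in a 6-endo ketyl–olefin reductive cyclisation under the same chair control. This comes back to the route at hydroxy ketone 18.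

2. Step 11. The axial alkoxyphosphonium group is antiperiplanar to an axial C9–H and sits next to a quaternary carbon, so elimination toward C9 or ionisation with a 1,2-methyl shift from C11 may outrun the SN2 displacement. The tertiary alcohol may also be activated. Fallback: setting out from diol 19, selective sulfonylation of the secondary alcohol (ClCH2SO2Cl, pyridine, CH2Cl2, 0 °C) should give the isolable chloromethanesulfonate F2. Displacement of this much better leaving group with LiBr in DMF at 40 °C, again with inversion, comes back to the route at bromide 20.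

3. Step 6. SN2 attack of a hindered tetrasubstituted enolate on an unactivated homoallylic iodide may be slow, E2 loss of HI from the iodide may compete, and facial selectivity may be incomplete. Fallback: setting out from lactone 11, the same enolate is alkylated with the far more reactive allyl bromide, again anti to the C6 chain, to give the allyl lactone F3. Chemoselective hydroboration of the terminal alkene (9-BBN, then NaOH/H2O2) should give the primary alcohol F4, and Swern oxidation the aldehyde F5. Wittig olefination with Ph3P=C(CH3)2 (from isopropyltriphenylphosphonium iodide and n-BuLi, THF, −78 → 0 °C) comes back to the route at lactone 14.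

Further compounds
F1 | step 9 | (3S,6E)-8-(tert-butyldimethylsilyloxy)-6-methyl-3-[(3S)-3,7-dimethyl-4-oxoocta-1,6-dien-3-yl... vinyl ketone: 16 with the cyclopropanol replaced by a C10 ketone bearing the C9=C8 vinyl group | CC(=O)[C@@H](CC/C(C)=C/CO[Si](C)(C)C(C)(C)C)[C@](C)(CCC=C(C)C)C(=O)C=C
F2 | step 11 | C10 chloromethanesulfonate of diol 19 (10R) | CC(C)(C)[Si](C)(C)OC/C=C(\C)CC[C@H]1[C@](C)(CCC=C(C)C)[C@H](OS(=O)(=O)CCl)CC[C@@]1(C)O
F3 | step 6 | (3S,4S,5R)-3-allyl-4-[(3E)-5-(tert-butyldimethylsilyloxy)-3-methylpent-3-en-1-yl]-3,5-dimethyloxolan-2-one | C[C@H]1OC(=O)[C@@](C)(CC=C)[C@@H]1CC/C(C)=C/CO[Si](C)(C)C(C)(C)C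
F4 | step 6 | (3S,4S,5R)-4-[(3E)-5-(tert-butyldimethylsilyloxy)-3-methylpent-3-en-1-yl]-3-(3-hydroxypropyl)-3,5-dimethyloxolan-2-one | C[C@H]1OC(=O)[C@@](C)(CCCO)[C@@H]1CC/C(C)=C/CO[Si](C)(C)C(C)(C)C
F5 | step 6 | 3-{(3S,4S,5R)-4-[(3E)-5-(tert-butyldimethylsilyloxy)-3-methylpent-3-en-1-yl]-3,5-dimethyl-2-oxooxolan-3-yl}propanal | C[C@H]1OC(=O)[C@@](C)(CCC=O)[C@@H]1CC/C(C)=C/CO[Si](C)(C)C(C)(C)C
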